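The runs were generated by integration with made-up constants, noise included.

Of the 2.00 mM of E charged in the south-east run, I take 1.3 mM to be caught by L, one D each, and the remainder to begin chains.

- south-east: X 20 mM; E 10 mol%; L 1.3 mM; run made earlier
- flask: X 20 mM; E 10 mol%; L 2.6 mM; time 5.0 min

south-east run (percent of the X charged)

| time / s | Q / % | X / % |
|---|---|---|
| 10.0 | 4.2 | 95.1 |
| 15.0 | 6.7 | 93.1 |
| 40.0 | 13.9 | 86.1 |
| 90.0 | 23.1 | 75.6 |

(each reading ± 0.5 percentage points)

- a species is counted by the X in it: one J counts as two
- the average divides the monomer in chains by the number of chains begun, living and dead together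
- the analysis behind the earlier runs scatters by 0.5 percentage points, standard deviation
- reactions considered so far: X + G -> Q + G; E -> D; X + D -> G + Q; 2 X -> J; Q + G -> X + G; D + L -> Z
- the earlier runs do not show the number of chains; that part of a forecast is a guess

- average number of monomer units in a chain (chains begun, living or dead) at 5.0 min
- part of the X that has reacted at 5.0 min

c(G) ≈ c(E) − c(L) = 0.700 mM

X + G and Q + G both pass through G, so I assume that what one chain gains depends on c(X) and not on how many chains there are, and I reckon that small quantity instead of the whole flask. The growth per chain w, the net units gained by one chain per second (a net turnover frequency), is the rise in c(Q) over a window divided by c(G):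

w, from 40.0 s to 90.0 s: 0.0526 /s

With the first unit of each chain added, this gives:

dp ≈ 1 + w·t = 16.8

The weak link is the window: c(X) stands at 86.1% to 75.6% of its charge there, while the flask starts at its full charge. The earlier window, with c(X) falling from 93.1% to 86.1%, gives a second value:

w, from 15.0 s to 40.0 s: 0.0823 /s

I expect the flask to pass through both ranges, so I use the mean, 0.0674 /s, and commit to dp ≈ 21.2. I leave c open, since in the flask L exceeds E, so that my difference c(E) − c(L) gives no count of chains.

The forecast says dp 22 and c 16%, with chains at “perhaps 0.15 mM, though this is a guess”.

The flask gives dp 21.3 and c 23.7%.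

    X + G → Q + G, rate k1*[G]*[X] (k = 8.59 /M/s)
    E → D (k = 0.253 /s)
    X + D → G + Q (k = 76.0 /M/s)
    2 X → J (k = 0.00151 /M/s)
    Q + G → X + G, rate k5*[G] as long as [Q] is above zero (k = 0.0801 /s)
    D + L → Z (k = 8380 /M/s)

In the flask, G stands at 0.210 mM after 5.00 min, and dp corresponds to a mean growth per chain of 0.0675 /s. In the neighbouring flask, with 10 mM of L, c(X) ends at 93.1%, above the 86.1% that closes the earlier window, so I use that window's w and reckon dp ≈ 25.7. That neighbouring flask holds G at 0.0395 mM and gives dp 26.4 with c 6.91%.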